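The oxolane is opened at its C4–C5 bond, C5 being the ring carbon that carries the trienyl chain. Because this carbon sits between the ring oxygen, a ring CH2 and the chain, it is built as a one-carbon linchpin at the acetal oxidation level: the (phenylsulfonyl)methyl ether of the C2 carbinol is lithiated and closes the ring 5-exo-tet onto a primary chloride, giving an anomeric sulfone in one operation. Ionisation of that sulfone then admits the whole C14 chain trans to the C2 side chain. The precursor is an acyclic anti-diol derivative made by iridium-catalysed allylation; the 1,2-dioxane is closed last by SN2 perhydrolysis and peroxy-Michael addition.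

Key step: step 7

Remark: locants C1–C24 in the Why lines follow the fatty acid chain of the target (C1 = CO2H; C3 and C6 = dioxane carbons; C7 and C10 = oxolane C2 and C5; C9 = oxolane C4).
Assumption: in step 2 the (R)-ligand is taken to deliver the (3R,4S) adduct; should the sense of induction prove opposite, the (S)-ligand is used.

Step 1
Reactants: 1 acrolein; 2 benzoic anhydride
Product: 3 prop-2-ene-1,1-diyl dibenzoate
Conditions: FeCl3 (cat.), CH2Cl2, 0 °C to rt
Reagents that add atoms: none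
Why: Lewis-acid-catalysed acylal formation, in which the anhydride adds across the aldehyde C=O as is general for aldehydes, creates no stereocentre.

Step 2
Reactants: 3 prop-2-ene-1,1-diyl dibenzoate; 4 propane-1,3-diol (excess)
Product: 5 (3R,4S)-4,6-dihydroxyhex-1-en-3-yl benzoate
Conditions: [Ir(cod)Cl]2 (cat.), (R)-SEGPHOS (cat.), 4-cyano-3-nitrobenzoic acid (cat.), Cs2CO3 (cat.), THF, 90 °C
Reagents that add atoms: none
Why: Krische allylation (iridium-catalysed transfer-hydrogenative carbonyl (α-acyloxy)allylation from the alcohol oxidation level): one primary carbinol is dehydrogenated and the aldehyde is captured by the (E)-σ-(benzoyloxy)allyl iridium species through a closed chair transition state, which should give the anti (erythro) C6/C7 pair, the ligand setting the absolute configuration, while excess diol suppresses double coupling.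

Step 3
Reactants: 5 (3R,4S)-4,6-dihydroxyhex-1-en-3-yl benzoate
Product: 6 (3R,4S)-6-chloro-4-hydroxyhex-1-en-3-yl benzoate
Conditions: PPh3, CCl4, pyridine, MeCN, 0 °C to rt
Reagents that add atoms: tetrachloromethane, ClC(Cl)(Cl)Cl
Why: Appel chlorination, in which the alkoxyphosphonium forms fastest at the unhindered primary hydroxyl and is displaced by chloride, should leave the secondary C7 hydroxyl, the allylic benzoate and both stereocentres untouched.

Step 4
Reactants: 6 (3R,4S)-6-chloro-4-hydroxyhex-1-en-3-yl benzoate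
Product: 8 (3R,4S)-6-chloro-4-[(phenylsulfonyl)methoxy]hex-1-en-3-yl benzoate, via chloromethyl ether 7 (not isolated)
Conditions: (CH2O)n, Me3SiCl, CH2Cl2, 0 °C to rt; evaporate; PhSO2Na, DMF, rt
Reagents that add atoms: paraformaldehyde (formaldehyde unit), C=O; sodium benzenesulfinate, [Na+].[O-]S(=O)c1ccccc1
Why: Chloromethyl ether formation followed by S-alkylation of the sulfinate by the oxocarbenium-like α-chloro ether gives the α-alkoxy sulfone under non-basic conditions, so the neighbouring benzoate should neither migrate nor cleave and the far less electrophilic primary alkyl chloride should stay in place.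

Step 5
Reactants: 8 (3R,4S)-6-chloro-4-[(phenylsulfonyl)methoxy]hex-1-en-3-yl benzoate
Product: 9 (3R,4S)-6-chloro-4-[(phenylsulfonyl)methoxy]hex-1-en-3-ol
Conditions: K2CO3 (cat.), MeOH, 0 °C
Reagents that add atoms: none
Why: Zemplén-type transesterification removes the benzoate, which the carbanion of step 7 would otherwise attack, while the α-alkoxy sulfone and the primary chloride should be inert to catalytic carbonate at 0 °C.

Step 6
Reactants: 9 (3R,4S)-6-chloro-4-[(phenylsulfonyl)methoxy]hex-1-en-3-ol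
Product: 10 tert-butyl{[(3R,4S)-6-chloro-4-[(phenylsulfonyl)methoxy]hex-1-en-3-yl]oxy}dimethylsilane
Conditions: TBSOTf, 2,6-lutidine, CH2Cl2, −78 to 0 °C
Reagents that add atoms: tert-butyldimethylsilyl trifluoromethanesulfonate, CC(C)(C)[Si](C)(C)OS(=O)(=O)C(F)(F)F
Why: Silylation of the allylic secondary alcohol with a silyl triflate gives a base-stable, non-participating and bulky ether at C6, as needed for steps 7 and 12.

Step 7
Reactants: 10 tert-butyl{[(3R,4S)-6-chloro-4-[(phenylsulfonyl)methoxy]hex-1-en-3-yl]oxy}dimethylsilane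
Product: 12 tert-butyldimethyl{[(1R)-1-[(2S,5RS)-5-(phenylsulfonyl)oxolan-2-yl]prop-2-en-1-yl]oxy}silane, via lithiated sulfone 11 (not isolated)
Conditions: LiN(iPr)2, THF/DMPU, −78 °C to rt
Reagents that add atoms: none
Why: LiN(iPr)2 removes the proton flanked by the sulfonyl group and the ether oxygen, and the α-alkoxy α-sulfonyl carbanion displaces the primary chloride in an intramolecular SN2 reaction, which forms the C9–C10 bond (oxolane C4–C5) and with it the ring. The closest known reactions are the alkylation of lithiated alkoxymethyl and 2-oxacycloalkyl (anomeric) phenyl sulfones and the cyclisation of ω-haloalkyl sulfones. The oxolane closes in the 5-exo-tet mode. The new sulfonyl-bearing stereocentre (oxolane C5) is formed without control, by design, because both epimers ionise to the same oxocarbenium ion in step 12; the two existing stereocentres carry no acidic hydrogen and should survive. The step needs C-alkylation to outrun E2 loss of HCl, acyl transfer and intermolecular alkylation; the substrate secures this by carrying no carbonyl group, an unhindered primary halide and a five-membered transition state, with DMPU raising the reactivity of the carbanion.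

Step 8
Reactants: 12 tert-butyldimethyl{[(1R)-1-[(2S,5RS)-5-(phenylsulfonyl)oxolan-2-yl]prop-2-en-1-yl]oxy}silane; 13 ethyl (2Z)-3-iodoprop-2-enoate
Product: 15 ethyl (2Z,6R)-6-[(tert-butyldimethylsilyl)oxy]-6-[(2S,5RS)-5-(phenylsulfonyl)oxolan-2-yl]hex-2-enoate, via alkylborane 14 (not isolated)
Conditions: 9-BBN-H, THF, 0 °C to rt; then 13, Pd(dppf)Cl2 (cat.), AsPh3 (cat.), Cs2CO3, DMF/H2O, rt
Reagents that add atoms: none
Why: Anti-Markovnikov hydroboration of the monosubstituted alkene followed by B-alkyl Suzuki–Miyaura coupling installs C1–C3 as the Michael acceptor without touching sulfone or silyl ether, and the enoate geometry is immaterial for the later ring closure.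

Step 9
Reactants: 16 8-chlorooct-1-yne
Product: 17 1-bromo-8-chlorooct-1-yne
Conditions: N-bromosuccinimide, AgNO3 (cat.), acetone, rt
Reagents that add atoms: N-bromosuccinimide, O=C1CCC(=O)N1Br
Why: Silver-catalysed electrophilic bromination of the terminal alkyne C–H leaves the alkyl chloride untouched.

Step 10
Reactants: 17 1-bromo-8-chlorooct-1-yne; 18 hex-5-en-1-yne (excess)
Product: 19 14-chlorotetradec-1-ene-5,7-diyne
Conditions: CuCl (cat.), NH2OH·HCl (cat.), n-BuNH2 (30% aq.), Et2O, 0 °C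
Reagents that add atoms: none
Why: Cadiot–Chodkiewicz coupling of the copper acetylide of 18 with the bromoalkyne gives the unsymmetrical 1,3-diyne, the alkene and the alkyl chloride being spectators.

Step 11
Reactants: 19 14-chlorotetradec-1-ene-5,7-diyne
Product: 20 (5Z,7Z)-14-chlorotetradeca-1,5,7-triene
Conditions: Zn dust activated with Cu(OAc)2 and AgNO3, MeOH/H2O, 40 °C
Reagents that add atoms: none
Why: Boland reduction, in which activated zinc in a protic medium delivers two hydrogens syn to each conjugated triple bond only, should give the (Z,Z)-diene and leave the isolated terminal alkene and the chloride alone.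

Step 12
Reactants: 15 ethyl (2Z,6R)-6-[(tert-butyldimethylsilyl)oxy]-6-[(2S,5RS)-5-(phenylsulfonyl)oxolan-2-yl]hex-2-enoate; 20 (5Z,7Z)-14-chlorotetradeca-1,5,7-triene
Product: 23 ethyl (2Z,6R)-6-[(tert-butyldimethylsilyl)oxy]-6-{(2S,5R)-5-[(7Z,9Z)-tetradeca-7,9,13-trien-1-yl]oxolan-2-yl}hex-2-enoate, via Grignard reagent 21 (not isolated), via diorganozinc 22 (not isolated)
Conditions: 20, Mg, THF, reflux; ZnBr2, THF, 0 °C to rt; then 15, rt
Reagents that add atoms: none
Why: Lewis-acid-mediated substitution of an anomeric sulfone by an organozinc reagent: ZnBr2 ionises the sulfone to the oxolanyl oxocarbenium ion and the alkyl group should be transferred to the face anti to the bulky (silyloxy)alkyl group at oxolane C2, setting C10 as R (2,5-trans), while the organozinc does not add to the enoate.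

Step 13
Reactants: 23 ethyl (2Z,6R)-6-[(tert-butyldimethylsilyl)oxy]-6-{(2S,5R)-5-[(7Z,9Z)-tetradeca-7,9,13-trien-1-yl]oxolan-2-yl}hex-2-enoate
Product: 24 ethyl (2Z,6R)-6-hydroxy-6-{(2S,5R)-5-[(7Z,9Z)-tetradeca-7,9,13-trien-1-yl]oxolan-2-yl}hex-2-enoate
Conditions: HF·pyridine, pyridine, THF, 0 °C to rt
Reagents that add atoms: none
Why: Desilylation with buffered HF·pyridine is slightly acidic and so should avoid the base-induced 5-exo oxa-Michael closure of the freed C6 hydroxyl onto the enoate.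

Step 14
Reactants: 24 ethyl (2Z,6R)-6-hydroxy-6-{(2S,5R)-5-[(7Z,9Z)-tetradeca-7,9,13-trien-1-yl]oxolan-2-yl}hex-2-enoate
Product: 25 ethyl (2Z,6R)-6-{(2S,5R)-5-[(7Z,9Z)-tetradeca-7,9,13-trien-1-yl]oxolan-2-yl}-6-{[(trifluoromethyl)sulfonyl]oxy}hex-2-enoate
Conditions: Tf2O, 2,6-lutidine, CH2Cl2, −78 °C; cold work-up and immediate use
Reagents that add atoms: trifluoromethanesulfonic anhydride, O=S(=O)(OS(=O)(=O)C(F)(F)F)C(F)(F)F
Why: O-Sulfonylation with retention at C6 gives a secondary triflate that the β-oxygen of the oxolane stabilises against ionisation, as in carbohydrate triflates.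

Step 15
Reactants: 25 ethyl (2Z,6R)-6-{(2S,5R)-5-[(7Z,9Z)-tetradeca-7,9,13-trien-1-yl]oxolan-2-yl}-6-{[(trifluoromethyl)sulfonyl]oxy}hex-2-enoate
Product: 27 ethyl 2-[(3S,6S)-6-{(2S,5R)-5-[(7Z,9Z)-tetradeca-7,9,13-trien-1-yl]oxolan-2-yl}-1,2-dioxan-3-yl]acetate, via hydroperoxide 26 (not isolated)
Conditions: H2O2 (anhydrous, Et2O solution, excess) premixed with KOtBu, THF, −20 to 0 °C, then rt
Reagents that add atoms: hydrogen peroxide, OO
Why: SN2 perhydrolysis then intramolecular peroxy-Michael addition: the weakly basic hydroperoxide anion should displace the triflate with inversion (C6 becomes S), and the peroxy anion then adds 6-exo-trig to the enoate, reversibly and through a chair with both substituents equatorial, which should set C3 as S (trans-3,6).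

Step 16
Reactants: 27 ethyl 2-[(3S,6S)-6-{(2S,5R)-5-[(7Z,9Z)-tetradeca-7,9,13-trien-1-yl]oxolan-2-yl}-1,2-dioxan-3-yl]acetate
Product: 28 2-[(3S,6S)-6-{(2S,5R)-5-[(7Z,9Z)-tetradeca-7,9,13-trien-1-yl]oxolan-2-yl}-1,2-dioxan-3-yl]acetic acid (target)
Conditions: LiOH, THF/H2O, 0 °C; then aq. HCl to pH 4
Reagents that add atoms: lithium hydroxide, [Li+].[OH-]
Why: Saponification with cold aqueous hydroxide, which a dialkyl peroxide of the 1,2-dioxane type should tolerate, frees the acid without touching any stereocentre.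

Compound list
1 | acrolein | C=CC=O | starting material
2 | benzoic anhydride | O=C(OC(=O)c1ccccc1)c1ccccc1 | starting material
3 | prop-2-ene-1,1-diyl dibenzoate | C=CC(OC(=O)c1ccccc1)OC(=O)c1ccccc1 | intermediate
4 | propane-1,3-diol | OCCCO | starting material
5 | (3R,4S)-4,6-dihydroxyhex-1-en-3-yl benzoate | OCC[C@@H]([C@H](OC(=O)c1ccccc1)C=C)O | intermediate
6 | (3R,4S)-6-chloro-4-hydroxyhex-1-en-3-yl benzoate | ClCC[C@@H]([C@H](OC(=O)c1ccccc1)C=C)O | intermediate
7 | (3R,4S)-6-chloro-4-(chloromethoxy)hex-1-en-3-yl benzoate | ClCC[C@@H]([C@H](OC(=O)c1ccccc1)C=C)OCCl | intermediate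
8 | (3R,4S)-6-chloro-4-[(phenylsulfonyl)methoxy]hex-1-en-3-yl benzoate | ClCC[C@@H]([C@H](OC(=O)c1ccccc1)C=C)OCS(=O)(=O)c1ccccc1 | intermediate
9 | (3R,4S)-6-chloro-4-[(phenylsulfonyl)methoxy]hex-1-en-3-ol | ClCC[C@@H]([C@H](O)C=C)OCS(=O)(=O)c1ccccc1 | intermediate
10 | tert-butyl{[(3R,4S)-6-chloro-4-[(phenylsulfonyl)methoxy]hex-1-en-3-yl]oxy}dimethylsilane | ClCC[C@@H]([C@H](O[Si](C)(C)C(C)(C)C)C=C)OCS(=O)(=O)c1ccccc1 | intermediate
11 | 10 lithiated at the carbon between sulfonyl group and ether oxygen | ClCC[C@@H]([C@H](O[Si](C)(C)C(C)(C)C)C=C)OC([Li])S(=O)(=O)c1ccccc1 | intermediate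
12 | tert-butyldimethyl{[(1R)-1-[(2S,5RS)-5-(phenylsulfonyl)oxolan-2-yl]prop-2-en-1-yl]oxy}silane (both C5 epimers) | O=S(=O)(c1ccccc1)C1CC[C@@H]([C@H](O[Si](C)(C)C(C)(C)C)C=C)O1 | intermediate
13 | ethyl (2Z)-3-iodoprop-2-enoate | CCOC(=O)/C=C\I | starting material
14 | 9-{(3R)-3-[(tert-butyldimethylsilyl)oxy]-3-[(2S,5RS)-5-(phenylsulfonyl)oxolan-2-yl]propyl}-9-borabicyclo[3.3.1]nonane | O=S(=O)(c1ccccc1)C1CC[C@@H]([C@H](O[Si](C)(C)C(C)(C)C)CCB2C3CCCC2CCC3)O1 | intermediate
15 | ethyl (2Z,6R)-6-[(tert-butyldimethylsilyl)oxy]-6-[(2S,5RS)-5-(phenylsulfonyl)oxolan-2-yl]hex-2-enoate | O=S(=O)(c1ccccc1)C1CC[C@@H]([C@H](O[Si](C)(C)C(C)(C)C)CC/C=C\C(=O)OCC)O1 | intermediate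
16 | 8-chlorooct-1-yne | C#CCCCCCCCl | starting material
17 | 1-bromo-8-chlorooct-1-yne | BrC#CCCCCCCCl | intermediate
18 | hex-5-en-1-yne | C#CCCC=C | starting material
19 | 14-chlorotetradec-1-ene-5,7-diyne | C=CCCC#CC#CCCCCCCCl | intermediate
20 | (5Z,7Z)-14-chlorotetradeca-1,5,7-triene | C=CCC/C=C\C=C/CCCCCCCl | intermediate
21 | (7Z,9Z)-tetradeca-7,9,13-trien-1-ylmagnesium chloride | C=CCC/C=C\C=C/CCCCCC[Mg]Cl | intermediate
22 | bis[(7Z,9Z)-tetradeca-7,9,13-trien-1-yl]zinc | C=CCC/C=C\C=C/CCCCCC[Zn]CCCCCC/C=C\C=C/CCC=C | intermediate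
23 | ethyl (2Z,6R)-6-[(tert-butyldimethylsilyl)oxy]-6-{(2S,5R)-5-[(7Z,9Z)-tetradeca-7,9,13-trien-1-yl]oxolan-2-yl}hex-2-enoate | C=CCC/C=C\C=C/CCCCCC[C@@H]1CC[C@@H]([C@H](O[Si](C)(C)C(C)(C)C)CC/C=C\C(=O)OCC)O1 | intermediate
24 | ethyl (2Z,6R)-6-hydroxy-6-{(2S,5R)-5-[(7Z,9Z)-tetradeca-7,9,13-trien-1-yl]oxolan-2-yl}hex-2-enoate | C=CCC/C=C\C=C/CCCCCC[C@@H]1CC[C@@H]([C@H](O)CC/C=C\C(=O)OCC)O1 | intermediate
25 | ethyl (2Z,6R)-6-{(2S,5R)-5-[(7Z,9Z)-tetradeca-7,9,13-trien-1-yl]oxolan-2-yl}-6-{[(trifluoromethyl)sulfonyl]oxy}hex-2-enoate | C=CCC/C=C\C=C/CCCCCC[C@@H]1CC[C@@H]([C@H](OS(=O)(=O)C(F)(F)F)CC/C=C\C(=O)OCC)O1 | intermediate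
26 | ethyl (2Z,6S)-6-hydroperoxy-6-{(2S,5R)-5-[(7Z,9Z)-tetradeca-7,9,13-trien-1-yl]oxolan-2-yl}hex-2-enoate | C=CCC/C=C\C=C/CCCCCC[C@@H]1CC[C@@H]([C@@H](OO)CC/C=C\C(=O)OCC)O1 | intermediate
27 | ethyl 2-[(3S,6S)-6-{(2S,5R)-5-[(7Z,9Z)-tetradeca-7,9,13-trien-1-yl]oxolan-2-yl}-1,2-dioxan-3-yl]acetate | C=CCC/C=C\C=C/CCCCCC[C@@H]1CC[C@@H]([C@@H]2CC[C@@H](CC(=O)OCC)OO2)O1 | intermediate
28 | 2-[(3S,6S)-6-{(2S,5R)-5-[(7Z,9Z)-tetradeca-7,9,13-trien-1-yl]oxolan-2-yl}-1,2-dioxan-3-yl]acetic acid | C=CCC/C=C\C=C/CCCCCC[C@@H]1CC[C@@H]([C@@H]2CC[C@@H](CC(=O)O)OO2)O1 | target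

Total step count: 16. Longest linear sequence: 13 steps (steps 1–8 and 12–16); steps 9–11 make the chain, which joins in step 12.

Steps most likely to fail

Step 15. E2 loss of triflic acid, attack of hydroperoxide anion on the ester or enoate, and over-alkylation to a dialkyl peroxide may all compete with the substitution at the hindered secondary carbon. The fallback sets out from 25 and comes back at 27. The triflate is displaced with a monoprotected hydroperoxide, 2-methoxypropan-2-yl hydroperoxide (made beforehand from 2-methoxypropene and H2O2), with KOtBu in THF at 0 °C. This should give the peroxyketal ethyl (2Z,6S)-6-[(2-methoxypropan-2-yl)peroxy]-6-{(2S,5R)-5-[(7Z,9Z)-tetradeca-7,9,13-trien-1-yl]oxolan-2-yl}hex-2-enoate F1 with inversion. AcOH/THF/H2O then releases the hydroperoxide 26, now isolated without any free hydroperoxide anion near the enoate, and Et2NH in CF3CH2OH closes the dioxane to 27.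

Step 12. Facial selectivity in the alkylation of the oxocarbenium ion may be low (cis and trans oxolanes), and β-hydride transfer from the alkylzinc may reduce the cation. The fallback sets out from 15 and comes back at 24, so that step 13 is skipped. HF·pyridine first removes the silyl group to give ethyl (2Z,6R)-6-hydroxy-6-[(2S,5RS)-5-(phenylsulfonyl)oxolan-2-yl]hex-2-enoate F2. ZnBr2 in CH2Cl2 then lets the C6 hydroxyl capture the oxocarbenium ion as the bicyclic acetal ethyl (2Z)-5-[(1S,3R,4S)-2,7-dioxabicyclo[2.2.1]heptan-3-yl]pent-2-enoate F3. Opening of F3 with the diorganozinc 22 and ZnBr2 should take place anti to the departing, metal-bound C6 oxygen, which is tied to the face of the side chain, and so give the trans alcohol 24.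

Step 7. Displacement of the chloride may be slow enough for the lithiated sulfone to decompose or to act as a base (E2). The fallback sets out from 6, comes back at 12 and closes the same bond with reversed polarity.
- The C7 hydroxyl is formylated (acetic formic anhydride, pyridine) to (3R,4S)-6-chloro-4-(formyloxy)hex-1-en-3-yl benzoate F4.
- NaI in acetone gives (3R,4S)-4-(formyloxy)-6-iodohex-1-en-3-yl benzoate F5.
- SmI2 in THF/HMPA at −78 °C generates the alkylsamarium, which should add to the formate carbonyl (intramolecular Barbier reaction, 5-exo-trig) to give the lactol (1R)-1-[(2S,5RS)-5-hydroxyoxolan-2-yl]prop-2-en-1-yl benzoate F6.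
- PhSO2H with CaCl2 in CH2Cl2 gives (1R)-1-[(2S,5RS)-5-(phenylsulfonyl)oxolan-2-yl]prop-2-en-1-yl benzoate F7.
- K2CO3 in MeOH gives (1R)-1-[(2S,5RS)-5-(phenylsulfonyl)oxolan-2-yl]prop-2-en-1-ol F8, and TBSOTf with 2,6-lutidine returns 12.

Further compounds
F1 | step 15 | ethyl (2Z,6S)-6-[(2-methoxypropan-2-yl)peroxy]-6-{(2S,5R)-5-[(7Z,9Z)-tetradeca-7,9,13-trien-1-yl]oxolan-2-yl}hex-2-enoate | C=CCC/C=C\C=C/CCCCCC[C@@H]1CC[C@@H]([C@@H](OOC(C)(C)OC)CC/C=C\C(=O)OCC)O1
F2 | step 12 | ethyl (2Z,6R)-6-hydroxy-6-[(2S,5RS)-5-(phenylsulfonyl)oxolan-2-yl]hex-2-enoate | O=S(=O)(c1ccccc1)C1CC[C@@H]([C@H](O)CC/C=C\C(=O)OCC)O1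
F3 | step 12 | ethyl (2Z)-5-[(1S,3R,4S)-2,7-dioxabicyclo[2.2.1]heptan-3-yl]pent-2-enoate | [C@H]12CC[C@H](O1)[C@@H](CC/C=C\C(=O)OCC)O2
F4 | step 7 | (3R,4S)-6-chloro-4-(formyloxy)hex-1-en-3-yl benzoate | ClCC[C@@H]([C@H](OC(=O)c1ccccc1)C=C)OC=O
F5 | step 7 | (3R,4S)-4-(formyloxy)-6-iodohex-1-en-3-yl benzoate | ICC[C@@H]([C@H](OC(=O)c1ccccc1)C=C)OC=O
F6 | step 7 | (1R)-1-[(2S,5RS)-5-hydroxyoxolan-2-yl]prop-2-en-1-yl benzoate | OC1CC[C@@H]([C@H](OC(=O)c2ccccc2)C=C)O1
F7 | step 7 | (1R)-1-[(2S,5RS)-5-(phenylsulfonyl)oxolan-2-yl]prop-2-en-1-yl benzoate | O=S(=O)(c1ccccc1)C1CC[C@@H]([C@H](OC(=O)c2ccccc2)C=C)O1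
F8 | step 7 | (1R)-1-[(2S,5RS)-5-(phenylsulfonyl)oxolan-2-yl]prop-2-en-1-ol | O=S(=O)(c1ccccc1)C1CC[C@@H]([C@H](O)C=C)O1
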